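**Plan**

1. Retrosynthesis: the cage is opened at C8–C16 and C13–C18 in one operation, after two helper oxygens (C7=O, C18–OH) are put back. The 6/7‑fused diketone that results is cut at C14–C15 (Claisen), C15–CH3, C8–C12 and C9–C11 (enone three‑component coupling), ring A at C1=C2 (metathesis) and ring B by a Diels–Alder reaction.
2. Enabling feature: C8 (α to a temporary C7 ketone) and C13 (α to the C14 ketone) are two enolisable carbons 1,3 to each other across C12. C16 (β‑carbon of a 3‑methoxycarbonylbutenolide) and its ester carbon C18 are two electrophilic carbons 1,3 to each other across C17. One base‑mediated Michael–Claisen annulation joins the pairs and closes the cyclopentane C8–C9–C11–C15–C16 and the ring C13–C14–C15–C16–C17–C18, i.e. the bicyclo[2.2.2]octane.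
3. Forward order: ring B (Diels–Alder), ring A (ring‑closing metathesis), side chains at C9 and C8, seven‑membered ring (Claisen), C15 methyl, butenolide (Knoevenagel), key annulation, then C18–OH → H (enol triflate) and C7=O → CH2 (tosylhydrazone).
4. Stereochemistry: C10 and C5 from the catalyst and the (E)‑dienophile; C9 from cuprate attack anti to the C10 methyl; C15 from convex‑face methylation of the cis‑fused 6/7 system; C8, C16 and C13 follow from C9 and C15 through the rings closed in the key step.

Key step: step 15

Labels used for description only (not an official numbering): ring A = O–C3(=O)–C2=C1–C10–C5–C4(CH3)2; ring B = C5–C6–C7–C8–C9–C10; C11 = CH2 on C9; C12 = CH2 on C8; C13 = C(CH3) bridgehead; C14 = ketone; C15 = C(CH3); C16 = quaternary carbon bonded to C8; C17=C18 = the alkene (C18 is CH); C19 = butyrolactone C=O; C20 = OCH2; β = face of the C10 methyl.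

Assumption: the Cr(III)–salen catalyst is taken to show on this β‑carbethoxy enal the facial sense known for α‑substituted acroleins; the catalyst enantiomer that gives 3 as drawn is used.

Remark: C13 (from 13 on) and the carbinol carbon in 14 and 15 are carried as epimer mixtures and are left unspecified in the SMILES; C8 stays epimerisable until step 15.

**Route**

Step 1
Reactants: 1 (E)-3-(tert-butyldimethylsilyloxy)-N,N-dimethylbuta-1,3-dien-1-amine; 2 ethyl (E)-3-methyl-4-oxobut-2-enoate
Product: 3 ethyl 5-(tert-butyldimethylsilyloxy)-3-(dimethylamino)-2-formyl-2-methylcyclohex-4-ene-1-carboxylate (CHO trans to CO2Et)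
Conditions: (salen)Cr(III)SbF6 (5 mol %), 4 Å MS, CH2Cl2, −40 °C; crude adduct used as such
Reagents that add atoms: none
Why: Cr(III)–salen‑catalysed enantioselective Diels–Alder reaction of an aminosiloxydiene with an α‑substituted enal: the chromium‑bound aldehyde should direct the nucleophilic CH2 terminus of the diene to the ester‑bearing carbon, the (E)‑geometry is carried into the trans CHO/CO2Et relationship (10‑CH3 trans to H‑5), and the catalyst should fix the absolute configuration at C10.

Step 2
Reactants: 3 Diels–Alder adduct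
Product: 4 ethyl 5-(tert-butyldimethylsilyloxy)-3-(dimethylamino)-2-methyl-2-vinylcyclohex-4-ene-1-carboxylate
Conditions: Ph3PCH3Br, KHMDS, THF, −78 → 0 °C
Reagents that add atoms: methyltriphenylphosphonium bromide, C[P+](c1ccccc1)(c1ccccc1)c1ccccc1.[Br-]
Why: Wittig methylenation of the only free carbonyl group (the ketone is still masked as the silyl enol ether), so that the ester alone can take up the Grignard reagent in step 3.

Step 3
Reactants: 4 vinyl ester
Product: 6 5-(2-hydroxypropan-2-yl)-4-methyl-4-vinylcyclohex-2-en-1-one (vinyl trans to the carbinol group), via tertiary alcohol silyl enol ether 5 (not isolated)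
Conditions: MeMgBr (4 equiv), THF, −20 → 0 °C; then 1 M HCl, THF, 0 °C
Reagents that add atoms: methylmagnesium bromide, C[Mg]Br
Why: double Grignard addition to the ester builds the C4 carbinol, and the acidic work‑up hydrolyses the silyl enol ether and eliminates dimethylamine (E1cB), the usual unmasking of an aminosiloxydiene adduct to the cyclohexenone.

Step 4
Reactants: 6 hydroxy enone
Product: 7 2-(2-methyl-5-oxo-2-vinylcyclohex-3-en-1-yl)propan-2-yl acrylate
Conditions: acryloyl chloride, i-Pr2NEt, DMAP (cat.), CH2Cl2, 0 → 40 °C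
Reagents that add atoms: acryloyl chloride, C=CC(=O)Cl
Why: DMAP‑catalysed acylation of the tertiary alcohol by an acid chloride.

Step 5
Reactants: 7 acrylate
Product: 8 AB enone lactone: Z‑enoate ε‑lactone (ring A) trans‑fused to the cyclohex-8-en-7-one (10β‑CH3, 5α‑H)
Conditions: Hoveyda–Grubbs II (5 mol %), toluene, 80 °C
Reagents that add atoms: none
Why: ring‑closing metathesis of a vinyl group with an acrylate should give ring A directly at its final oxidation level; the gem‑dimethyl group and the trans‑diequatorial arms favour closure, and the ring enone is an inert (type IV) alkene.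

Step 6
Reactants: 8 AB enone lactone; 9 but-3-enylmagnesium bromide; 10 methyl 2-(bromomethyl)acrylate
Product: 12 AB lactone 7-ketone with 9α-(but-3-enyl) and 8β-[2-(methoxycarbonyl)allyl] groups, via magnesium enolate 11 (not isolated)
Conditions: 9 (1.5 equiv), CuBr·SMe2 (10 mol %), THF, −78 → −30 °C; then 10, DMPU, −30 → 0 °C
Reagents that add atoms: none
Why: copper‑catalysed conjugate addition should occur anti to the axial C10 methyl (as in 1α‑alkylation of steroidal 1‑en‑3‑ones) and set C9, and the regiodefined enolate is C‑alkylated at C8 by the allylic bromide (three‑component conjugate addition–enolate trapping), trans to the new C9 group.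

Step 7
Reactants: 12 acrylate ketone
Product: 13 AB lactone 7-ketone with 9α-(but-3-enyl) and 8β-(3-methoxy-3-oxo-2-methylpropyl) groups (C13 epimers)
Conditions: [(Ph3P)CuH]6 (5 mol %), (EtO)2MeSiH, t-BuOH, toluene, 0 °C → rt
Reagents that add atoms: none
Why: copper hydride conjugate reduction should select the unhindered 2‑substituted acrylate over the β‑neopentyl ring‑A enoate, the saturated ketone and the terminal alkene; both C13 epimers serve because C13 is enolised later.

Step 8
Reactants: 13 ester alkene
Product: 14 9α-(3,4-dihydroxybutyl) diol (carbinol epimers)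
Conditions: OsO4 (2 mol %), NMO, acetone/H2O, 0 °C → rt
Reagents that add atoms: osmium tetroxide (catalytic oxygen carrier), O=[Os](=O)(=O)=O; N-methylmorpholine N-oxide, C[N+]1([O-])CCOCC1; water, O
Why: catalytic dihydroxylation (Upjohn) of the electron‑rich terminal alkene in preference to the electron‑poor, hindered ring‑A enoate.

Step 9
Reactants: 14 diol
Product: 15 primary tert-butyldimethylsilyl ether of 14
Conditions: TBSCl (1.05 equiv), imidazole, DMF, 0 °C
Reagents that add atoms: tert-butyldimethylsilyl chloride, CC(C)(C)[Si](C)(C)Cl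
Why: selective silylation of the primary hydroxyl group.

Step 10
Reactants: 15 mono‑silyl ether
Product: 16 9α-[4-(tert-butyldimethylsilyloxy)-3-oxobutyl] ketone
Conditions: Dess–Martin periodinane, NaHCO3, CH2Cl2, rt
Reagents that add atoms: none
Why: Dess–Martin oxidation of the secondary alcohol to the α‑silyloxy ketone.

Step 11
Reactants: 16 keto ester
Product: 17 seven-membered β-diketone: ring C8–C12–C13–C14(=O)–C15–C11–C9 with a silyloxyacetyl group on C15 (cis-fused, H-8 and H-9 β)
Conditions: t-BuOK (2.2 equiv), THF, 0 °C → rt; then 1 M HCl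
Reagents that add atoms: none
Why: intramolecular crossed Claisen condensation (ketone enolate carbon C15 onto the methyl ester carbon C14) under thermodynamic control, where only this closure gives a product drained as a stabilised β‑diketone enolate; C8 equilibrates to the cis‑fused isomer with C12 equatorial.

Step 12
Reactants: 17 β‑diketone
Product: 18 15-methyl β-diketone (15-CH3 β, syn to H-9; silyloxyacetyl group α, syn to C10)
Conditions: MeI, K2CO3, acetone, rt
Reagents that add atoms: iodomethane, CI
Why: C‑alkylation of the β‑diketone enolate on the convex β face of the cis‑fused bicyclo[5.4.0] system (the face of H‑8 and H‑9, anti to C10) should set the C15 quaternary centre.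

Step 13
Reactants: 18 silyl ether
Product: 19 15-(hydroxyacetyl) diketone
Conditions: HF·pyridine, THF, 0 °C → rt
Reagents that add atoms: none
Why: fluoride cleavage of the silyl ether under non‑basic conditions, which spare the non‑enolisable β‑diketone from retro‑Claisen cleavage.

Step 14
Reactants: 19 hydroxy ketone; 20 methyl 3-chloro-3-oxopropanoate
Product: 22 key precursor: 6/7-fused 7,14-diketone with a 3-(methoxycarbonyl)-2-oxo-2,5-dihydrofuran-4-yl group on C15, via mixed malonate ester 21 (not isolated)
Conditions: 20, pyridine, CH2Cl2, 0 °C; then TiCl4, pyridine, THF, 0 °C → rt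
Reagents that add atoms: none
Why: O‑acylation followed by TiCl4/pyridine Knoevenagel cyclocondensation of the malonate onto the adjacent ketone gives the butenolide (C16=C17); the weak base should not enolise the C7 ketone, so the acceptor is kept for step 15.

Step 15
Reactants: 22 key precursor
Product: 24 18-hydroxy-7-oxo-andilesin B (enol form of the β-keto lactone), via Michael adduct 23 (not isolated)
Conditions: t-BuOK (1.5 equiv), t-BuOH/THF 1:4, 0 → 50 °C, argon; then 1 M HCl
Reagents that add atoms: none
Why: tert‑Butoxide equilibrates the enolisable positions; the C7 enolate adds through C8 to C16 (5‑exo‑trig Michael addition, closing the cyclopentane C8–C9–C11–C15–C16), and the C14 enolate then attacks through C13 the ester carbon C18 with loss of methoxide (6‑exo‑trig Claisen/Dieckmann acyl substitution, closing the ring C13–C18 and with it the bicyclo[2.2.2]octane); attack at the lactone carbonyl followed by relactonisation would give the same compound. The closest known reaction type is the Michael–Claisen annulation of an enolate with an alkylidene malonate, as in the dimedone synthesis, here run within one molecule with two ketone α‑carbons as the 1,3‑dinucleophile. C8 and C16 are controlled by C9 and C15: the tether C9–C11–C15 allows only a cis‑fused cyclopentane, so C16 bonds to the α face of C8 and C12 ends β; the Michael step is reversible, so only the C16 epimer whose malonate carbon faces C13 is drained, and the bridgehead C13 has no choice. The cascade is driven by the β‑keto lactone enolate (C17 between C18 and C19), which also shields the non‑enolisable C14/C18 diketone from retro‑Claisen cleavage. The selectivity needed is addition from C8 and not from C6 or C13 (seven‑ or four‑membered rings), and survival of the ring‑A lactone and of the C14–C15 bond; ring size, the hindered non‑nucleophilic base and the lack of acidic hydrogens in ring A should secure it.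

Step 16
Reactants: 24 enol
Product: 25 C18 enol triflate
Conditions: Tf2O, i-Pr2NEt, CH2Cl2, −78 °C
Reagents that add atoms: trifluoromethanesulfonic anhydride, O=S(=O)(OS(=O)(=O)C(F)(F)F)C(F)(F)F
Why: O‑triflation of a β‑keto ester‑type enol to the vinyl triflate.

Step 17
Reactants: 25 enol triflate
Product: 26 7-oxo-andilesin B
Conditions: Pd(OAc)2 (5 mol %), PPh3 (10 mol %), HCO2H, Et3N, DMF, 60 °C
Reagents that add atoms: none
Why: palladium‑catalysed formate reduction of the enol triflate replaces the helper oxygen at C18 by hydrogen and leaves the C17=C18 alkene in place.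

Step 18
Reactants: 26 7-oxo-andilesin B
Product: 27 C7 tosylhydrazone
Conditions: TsNHNH2, AcOH (cat.), EtOH, 60 °C
Reagents that add atoms: p-toluenesulfonyl hydrazide, Cc1ccc(cc1)S(=O)(=O)NN
Why: hydrazone formation at the C7 ketone; the C14 ketone, flanked by two quaternary carbons, should not react.

Step 19
Reactants: 27 tosylhydrazone
Product: 28 andilesin B
Conditions: catecholborane, CHCl3, 0 °C → rt; then NaOAc·3H2O, reflux
Reagents that add atoms: none
Why: catecholborane reduction of the tosylhydrazone (a mild, non‑basic Wolff–Kishner equivalent) converts C7 to CH2 without touching the lactones, the alkenes or the hindered ketone.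

**Compound list**

1 | (E)-3-(tert-butyldimethylsilyloxy)-N,N-dimethylbuta-1,3-dien-1-amine | CN(C)/C=C/C(=C)O[Si](C)(C)C(C)(C)C | starting material
2 | ethyl (E)-3-methyl-4-oxobut-2-enoate | CCOC(=O)/C=C(\C)C=O | starting material
3 | ethyl 5-(tert-butyldimethylsilyloxy)-3-(dimethylamino)-2-formyl-2-methylcyclohex-4-ene-1-carboxylate (CHO trans to CO2Et, cis to NMe2) | O=C[C@@]1(C)[C@H](C(=O)OCC)CC(O[Si](C)(C)C(C)(C)C)=C[C@H]1N(C)C | intermediate
4 | ethyl 5-(tert-butyldimethylsilyloxy)-3-(dimethylamino)-2-methyl-2-vinylcyclohex-4-ene-1-carboxylate | C=C[C@@]1(C)[C@H](C(=O)OCC)CC(O[Si](C)(C)C(C)(C)C)=C[C@H]1N(C)C | intermediate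
5 | 2-[5-(tert-butyldimethylsilyloxy)-3-(dimethylamino)-2-methyl-2-vinylcyclohex-4-en-1-yl]propan-2-ol (as magnesium alkoxide) | C=C[C@@]1(C)[C@H](C(C)(C)O)CC(O[Si](C)(C)C(C)(C)C)=C[C@H]1N(C)C | intermediate
6 | 5-(2-hydroxypropan-2-yl)-4-methyl-4-vinylcyclohex-2-en-1-one (vinyl trans to carbinol group) | C=C[C@@]1(C)[C@H](C(C)(C)O)CC(=O)C=C1 | intermediate
7 | 2-(2-methyl-5-oxo-2-vinylcyclohex-3-en-1-yl)propan-2-yl acrylate | C=C[C@@]1(C)[C@H](C(C)(C)OC(=O)C=C)CC(=O)C=C1 | intermediate
8 | AB enone lactone (ring A Z‑enoate ε‑lactone trans‑fused to cyclohex-8-en-7-one; 10β‑CH3, 5α‑H) | CC1(C)OC(=O)C=C[C@@]2(C)[C@H]1CC(=O)C=C2 | intermediate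
9 | but-3-enylmagnesium bromide | C=CCC[Mg]Br | starting material
10 | methyl 2-(bromomethyl)acrylate | C=C(CBr)C(=O)OC | starting material
11 | magnesium enolate (C7–OMgBr, C7=C8) of the 9α‑butenyl adduct | CC1(C)OC(=O)C=C[C@@]2(C)[C@H]1CC(O[Mg]Br)=C[C@H]2CCC=C | intermediate
12 | 7-ketone with 9α-(but-3-enyl) and 8β-[2-(methoxycarbonyl)allyl] (H‑9 β; kinetic trans isomer shown) | CC1(C)OC(=O)C=C[C@@]2(C)[C@H]1CC(=O)[C@H](CC(=C)C(=O)OC)[C@H]2CCC=C | intermediate
13 | 7-ketone with 9α-(but-3-enyl) and 8β-(3-methoxy-3-oxo-2-methylpropyl) (C13 epimers) | CC1(C)OC(=O)C=C[C@@]2(C)[C@H]1CC(=O)[C@H](CC(C)C(=O)OC)[C@H]2CCC=C | intermediate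
14 | 9α-(3,4-dihydroxybutyl) diol | CC1(C)OC(=O)C=C[C@@]2(C)[C@H]1CC(=O)[C@H](CC(C)C(=O)OC)[C@H]2CCC(O)CO | intermediate
15 | primary TBS ether of 14 | CC1(C)OC(=O)C=C[C@@]2(C)[C@H]1CC(=O)[C@H](CC(C)C(=O)OC)[C@H]2CCC(O)CO[Si](C)(C)C(C)(C)C | intermediate
16 | 9α-[4-(tert-butyldimethylsilyloxy)-3-oxobutyl] keto ester | CC1(C)OC(=O)C=C[C@@]2(C)[C@H]1CC(=O)[C@H](CC(C)C(=O)OC)[C@H]2CCC(=O)CO[Si](C)(C)C(C)(C)C | intermediate
17 | seven-membered β-diketone, 15-(silyloxyacetyl)-14-ketone, cis-fused (H‑8, H‑9 β), enolisable at C15 | CC1(C)OC(=O)C=C[C@@]2(C)[C@H]1CC(=O)[C@H]3CC(C)C(=O)C(C(=O)CO[Si](C)(C)C(C)(C)C)C[C@@H]23 | intermediate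
18 | 15-methyl β-diketone (15‑CH3 syn to H‑9, acyl syn to C10) | CC1(C)OC(=O)C=C[C@@]2(C)[C@H]1CC(=O)[C@H]3CC(C)C(=O)[C@@](C)(C(=O)CO[Si](C)(C)C(C)(C)C)C[C@@H]23 | intermediate
19 | 15-(hydroxyacetyl) diketone | CC1(C)OC(=O)C=C[C@@]2(C)[C@H]1CC(=O)[C@H]3CC(C)C(=O)[C@@](C)(C(=O)CO)C[C@@H]23 | intermediate
20 | methyl 3-chloro-3-oxopropanoate (methyl malonyl chloride) | COC(=O)CC(=O)Cl | starting material
21 | mixed malonate ester of 19 | CC1(C)OC(=O)C=C[C@@]2(C)[C@H]1CC(=O)[C@H]3CC(C)C(=O)[C@@](C)(C(=O)COC(=O)CC(=O)OC)C[C@@H]23 | intermediate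
22 | key precursor: 7,14-diketone with the 3-(methoxycarbonyl)butenolide on C15 | CC1(C)OC(=O)C=C[C@@]2(C)[C@H]1CC(=O)[C@H]3CC(C)C(=O)[C@@](C)(C4=C(C(=O)OC)C(=O)OC4)C[C@@H]23 | intermediate
23 | Michael adduct (C8–C16 formed; malonate‑type C17–H) | CC1(C)OC(=O)C=C[C@@]2(C)[C@H]1CC(=O)[C@@]13CC(C)C(=O)[C@](C)(C[C@@H]23)[C@]14COC(=O)C4C(=O)OC | intermediate
24 | 18-hydroxy-7-oxo-andilesin B (enol form) | CC1(C)OC(=O)C=C[C@@]2(C)[C@H]1CC(=O)[C@@]13C[C@@]4(C)C(O)=C5C(=O)OC[C@]51[C@@](C)(C[C@@H]23)C4=O | intermediate
25 | C18 enol triflate of 24 | CC1(C)OC(=O)C=C[C@@]2(C)[C@H]1CC(=O)[C@@]13C[C@@]4(C)C(OS(=O)(=O)C(F)(F)F)=C5C(=O)OC[C@]51[C@@](C)(C[C@@H]23)C4=O | intermediate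
26 | 7-oxo-andilesin B | CC1(C)OC(=O)C=C[C@@]2(C)[C@H]1CC(=O)[C@@]13C[C@@]4(C)C=C5C(=O)OC[C@]51[C@@](C)(C[C@@H]23)C4=O | intermediate
27 | C7 tosylhydrazone of 26 | CC1(C)OC(=O)C=C[C@@]2(C)[C@H]1CC(=NNS(=O)(=O)c6ccc(C)cc6)[C@@]13C[C@@]4(C)C=C5C(=O)OC[C@]51[C@@](C)(C[C@@H]23)C4=O | intermediate
28 | andilesin B | CC1(C)OC(=O)C=C[C@@]2(C)[C@H]1CC[C@@]13C[C@@]4(C)C=C5C(=O)OC[C@]51[C@@](C)(C[C@@H]23)C4=O | target

**Count and risks**

Total step count: 19. Longest linear sequence: 19 steps (from 1 and 2).

Step 15. The cascade may stall at the γ‑deprotonated butenolide or revert by retro‑Michael reaction, because ring B has to become a twist‑boat, and alkoxide may cleave the C14–C15 bond (retro‑Claisen). The fallback sets out from 22 and comes back at 24; it makes the two bonds in two operations under different activation. Pyrrolidine and acetic acid in benzene should convert 22 into the C7 pyrrolidine enamine F1, which adds through C8 to C16 under neutral conditions (enamine Michael addition). Hydrolysis with aqueous acetic acid gives the Michael adduct 23, now isolated. Sodium hydride with a trace of methanol in THF then closes C13–C18 by Dieckmann‑type condensation to 24.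

Step 12. Facial selectivity of the methylation may be poor or reversed, and O‑methylation may compete. The fallback sets out from 8 and comes back at 18; it introduces the two C15 substituents in the opposite order, so that the oxygenated two‑carbon unit is the incoming electrophile. Vinylmagnesium bromide with CuBr·SMe2 on 8, trapping of the enolate with 2,4-dimethylpenta-1,4-dien-3-one and equilibration at C8 on work‑up give the vinyl isopropenyl ketone adduct F2. Ring‑closing metathesis (Grubbs II) gives the 15-methylcyclohept-15(11)-en-14-one F3. Copper hydride‑catalysed conjugate reduction with dimethylphenylsilane gives the regiodefined C14 silyl enol ether F4. A Mukaiyama aldol reaction with (tert-butyldimethylsilyloxy)acetaldehyde and BF3·OEt2 gives the aldol F5, and Dess–Martin oxidation gives 18; the face that methyl iodide took in step 12 is now taken by the aldehyde.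

Step 5. The metathesis catalyst may fail to engage the neopentyl vinyl group or the tertiary acrylate, so that oligomers form instead of the seven‑membered ring. The fallback sets out from 3 and comes back at 8; it closes ring A by carbonylation. (Iodomethyl)triphenylphosphonium iodide with NaHMDS (Z‑selective iodo‑olefination) converts the aldehyde 3 into the (Z)-vinyl iodide adduct F6. MeMgBr and acidic work‑up as in step 3 give the hydroxy enone vinyl iodide F7. Pd(PPh3)4, CO (1 atm), Et3N, DMF, 60 °C (carbonylative lactonisation onto the tertiary alcohol) gives 8.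

**Further compounds**

F1 | step 15 | C7 pyrrolidine enamine of 22 (C7=C8) | CC1(C)OC(=O)C=C[C@@]2(C)[C@H]1CC(N4CCCC4)=C3CC(C)C(=O)[C@@](C)(C4=C(C(=O)OC)C(=O)OC4)C[C@@H]23
F2 | step 12 | 7-ketone with 9α-vinyl and 8-(2,4-dimethyl-3-oxopent-4-enyl) groups (C8 equilibrated, C12 α) | CC1(C)OC(=O)C=C[C@@]2(C)[C@H]1CC(=O)[C@@H](CC(C)C(=O)C(C)=C)[C@H]2C=C
F3 | step 12 | cis-fused 15-methylcyclohept-15(11)-en-14-one | CC1(C)OC(=O)C=C[C@@]2(C)[C@H]1CC(=O)[C@H]3CC(C)C(=O)C(C)=C[C@@H]23
F4 | step 12 | C14 dimethylphenylsilyl enol ether (C14=C15) | CC1(C)OC(=O)C=C[C@@]2(C)[C@H]1CC(=O)[C@H]3CC(C)C(O[Si](C)(C)c4ccccc4)=C(C)C[C@@H]23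
F5 | step 12 | C15 aldol with 2-(tert-butyldimethylsilyloxy)-1-hydroxyethyl group | CC1(C)OC(=O)C=C[C@@]2(C)[C@H]1CC(=O)[C@H]3CC(C)C(=O)[C@@](C)(C(O)CO[Si](C)(C)C(C)(C)C)C[C@@H]23
F6 | step 5 | (Z)-vinyl iodide analogue of 4 | I/C=C\[C@@]1(C)[C@H](C(=O)OCC)CC(O[Si](C)(C)C(C)(C)C)=C[C@H]1N(C)C
F7 | step 5 | (Z)-vinyl iodide analogue of 6 | I/C=C\[C@@]1(C)[C@H](C(C)(C)O)CC(=O)C=C1
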